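The rate constants were drawn at random within sensible limits; the rest is arithmetic.

You asked for a quick number, but no single half-life of free monomer can give one: by its reaction with initiator alone, the other concentrations held at their charge, the half-life is 27 min, longer than the 80 s of the run, so the decay of free monomer rests on the living ends, which are made from initiator and lost to transfer agent, and its decay constant moves with their concentration.

free monomer 0.0010 M (fed, over 6.0 s); transfer agent 0.0100 mM; initiator 1 mol%; time 80 s

    free monomer + initiator → living end + monomer in chains (k1 = 42.8 /M/s)
    2 initiator → spent initiator (k2 = 213 /M/s)
    living end + transfer agent → dead chain (k3 = 567 /M/s)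
    free monomer + living end → monomer in chains + living end, rate k4*[living end]*[free monomer] (k4 = 2700 /M/s)

- two of one species on the left: rate k times its square, two consumed each time
- the average divides the monomer in chains by the number of chains begun, living and dead together
- run time (flask): 80 s

1. average number of monomer units in a chain (chains begun, living or dead) at 80 s
2. part of the free monomer that has reacted at 80 s

That moving constant can be integrated, though: I take the fraction of free monomer left as exp(−X). I hold [free monomer] at its charge, so initiator of charge 0.0100 mM decays pseudo-first-order at a = 0.0428 /s, and I hold [transfer agent] at its charge, so ends die at b = 0.00567 /s. Self-reaction of initiator starts at 0.00426 /s, slower than a, so I let a share s = 0.909 of the initiator begin chains. Then [living end] follows s·0.0100 mM·a/(a−b)·(exp(−bt) − exp(−at)). Counting from the middle of the feed gives t = 77.0 s, and the integral gives X = 1.13 for the exposure, the growth constant times the time integral of [living end]. So I commit to c = 67.7%, and with 0.00876 mM of chains begun, to dp = 77.3.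

The forecast stands at 81 and 67.5%, “with only a small loss to self-reaction”; its dp is higher than mine.

The simulation gives dp = 80.8 and c = 67.4%.

Take the neighbouring flask, the same flask with 0.6 mol% of initiator. Its a and b are unchanged, so its exposure moves with the loading and with the new share, 0.944, which makes X = 0.703. For that flask the reckoning brings c to 50.5%, and with 0.00545 mM of chains begun, dp to 92.6. The simulated neighbouring flask gives c = 50.5% and dp = 95.0.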